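The five-membered ring A shares only C1 and C5 with ring B; these atoms lie β and α to the C6 carbonyl, and the other ring A atoms (C2, C3, C4) form a chain that ends in a tertiary carbinol. Both ring A bonds to ring B, C1–C2 and C4–C5, are therefore disconnected together, giving a cycloheptadienone and a ketone homoenolate. In a single operation the zinc homoenolate from 1-isopropylcyclopropanol adds 1,4 to 3,6-dimethylcyclohepta-2,5-dien-1-one and the resulting C5 enolate attacks the isopropyl ketone, creating ring A with C1, C4 and C5. Directed reduction, directed epoxidation and benzoylation finish the synthesis.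

Key step: step 6

Atom labels: C1 = ring-fusion carbon with CH3; C2, C3 = CH2 of ring A; C4 = C(OH)(iPr); C5 = ring-fusion CH; C6 = carbon with the benzoate; C7 = CH2; C8 (with CH3) and C9 = epoxide carbons; C10 = CH2. Ring A is five-membered, ring B seven-membered. The β face is that of the C1 methyl, the α face that of H-5. Names use azulene locants (C4 = 3, C5 = 3a, C6 = 4, C8 = 6, C9 = 7, C1 = 8a).

Assumption: the antipode of the chiral ligand in step 6 that gives the R configuration at C1 (8aR) is chosen after a first run; all later stereocentres are relayed from C1.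

Step 1
Reactants: 1 2,5-dimethylanisole
Product: 2 1-methoxy-2,5-dimethylcyclohexa-1,4-diene
Conditions: Li, t-BuOH, NH3(l)–THF, −78 → −33 °C
Reagents that add atoms: none
Why: Birch reduction: the two protons are delivered ortho and meta to the methoxy group, so that OMe and both methyl groups stay on the residual double bonds of the non-conjugated diene; no stereocentre is formed.

Step 2
Reactants: 2 1-methoxy-2,5-dimethylcyclohexa-1,4-diene, 3 bromoform
Product: 5 rac-7,7-dibromo-1-methoxy-3,6-dimethylbicyclo[4.1.0]hept-3-ene, via dibromocarbene 4 (not isolated)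
Conditions: KOtBu (1.2 equiv), pentane, −20 → 0 °C
Reagents that add atoms: bromoform (compound 3), BrC(Br)Br
Why: α-elimination gives dibromocarbene 4, whose electrophilic [2+1] addition (dihalocarbene cyclopropanation) should prefer the tetrasubstituted, oxygen-activated enol ether over the trisubstituted alkene; the two ring-fusion centres are cis by necessity, racemic, and are erased in step 3.

Step 3
Reactants: 5 rac-7,7-dibromo-1-methoxy-3,6-dimethylbicyclo[4.1.0]hept-3-ene
Product: 6 2-bromo-3,6-dimethylcyclohepta-2,5-dien-1-one
Conditions: AgNO3 (2 equiv), acetone–H2O (10:1), 0 °C → rt, dark; crude product used at once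
Reagents that add atoms: water, O
Why: silver-assisted loss of the endo bromide is concerted with disrotatory opening of the cyclopropane (cyclopropyl-to-allyl cation ring expansion), and hydrolysis of the methoxy-stabilised cation gives the ketone with the vinyl bromide at the α-carbon; no stereocentre remains.

Step 4
Reactants: 6 2-bromo-3,6-dimethylcyclohepta-2,5-dien-1-one
Product: 7 3,6-dimethylcyclohepta-2,5-dien-1-one
Conditions: Bu3SnH (1.1 equiv, slow addition), Pd(PPh3)4 (3 mol %), THF, rt
Reagents that add atoms: none
Why: palladium-catalysed hydrodebromination of a vinyl bromide: zerovalent palladium inserts into the activated C–Br bond of the α-bromoenone, hydride passes from tin to palladium and reductive elimination gives the enone under neutral conditions, with no acid or base to move the 5,6-double bond into conjugation.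

Step 5
Reactants: 8 methyl isobutyrate, 9 ethylmagnesium bromide (2.4 equiv)
Product: 10 1-isopropylcyclopropan-1-ol
Conditions: Ti(OiPr)4 (10 mol %), Et2O, rt; aq NH4Cl
Reagents that add atoms: ethylmagnesium bromide (compound 9), CC[Mg]Br
Why: Kulinkovich cyclopropanation: a titanium-bound ethylene unit, formed catalytically from two EtMgBr with loss of ethane, adds twice to the ester carbonyl and expels methoxide; no stereocentre is formed.

Step 6
Reactants: 7 3,6-dimethylcyclohepta-2,5-dien-1-one, 10 1-isopropylcyclopropan-1-ol (3 equiv)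
Product: 13 (3R,3aR,8aR)-3-hydroxy-6,8a-dimethyl-3-(propan-2-yl)-2,3,3a,5,8,8a-hexahydroazulen-4(1H)-one, via bis(4-methyl-3-oxopentyl)zinc 11 (not isolated), via C5 zinc enolate 12 (not isolated)
Conditions: 10, Et2Zn (1.5 equiv), toluene, 0 °C → rt; then 7, (CuOTf)2·C6H6 (2.5 mol %), chiral sulfonate-bearing imidazolinium NHC precursor (6 mol %), t-BuOMe, −20 °C → rt, hold at rt; aq NH4Cl, 0 °C
Reagents that add atoms: none
Why: Proposed new method: two cyclopropanols per Et2Zn give a zinc bis(cyclopropoxide) free of ethyl groups, strain release opens it to the β-zincio ketone 11, and transmetallation to the NHC-bound copper followed by 1,4-addition to the C5=C1–C6=O enone of 7 forms C1–C2 and leaves zinc enolate 12 at C5 only. The closest known reactions are copper-mediated transfers of cyclopropanol-derived zinc homoenolates, NHC–copper-catalysed dialkylzinc additions that build quaternary β-carbons on 3-methylcycloalkenones, and copper-catalysed conjugate addition–aldol cyclisations of keto-enones; their merger with a homoenolate as the nucleophile is not known. Ring A closes by a 5-(enolexo)-exo-trig aldol addition of C5 to the isopropyl ketone (C4–C5). C1 is set irreversibly by the chiral ligand, which selects the enone face; C4 is set by the zinc bridge between the C6 enolate oxygen and the ketone oxygen, which puts the C4 oxygen cis to C6 on ring A and the isopropyl group on the side of H-5; C5 stays correctable, by retro-aldol and re-closure of the aldolate and by enolisation towards C6, and on holding at room temperature should settle as the trans-fused chelate in which C2 and C4 are both equatorial on ring B. The step needs 1,4- rather than 1,2-addition, reaction at the conjugated C5=C1 bond only and a single enolate regioisomer: the soft copper-bound alkyl avoids the carbonyl, the isolated C8=C9 bond is no acceptor, and the enolate arises at C5 from the addition itself, so C7 is never deprotonated deliberately and the skipped alkene has no reason to move.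

Step 7
Reactants: 13 (3R,3aR,8aR)-3-hydroxy-6,8a-dimethyl-3-(propan-2-yl)-2,3,3a,5,8,8a-hexahydroazulen-4(1H)-one
Product: 14 (3R,3aS,4S,8aR)-6,8a-dimethyl-3-(propan-2-yl)-1,2,3,3a,4,5,8,8a-octahydroazulene-3,4-diol
Conditions: Me4NBH(OAc)3 (5 equiv), MeCN–AcOH (1:1), −20 °C → rt
Reagents that add atoms: none
Why: hydroxyl-directed triacetoxyborohydride reduction (Evans–Saksena): exchange of an acetate for the C4 hydroxyl ties boron to the β face and the hydride is delivered within this alkoxyborohydride to the same face of the C6 carbonyl, so the new C6 hydroxyl should be α (1,3-anti to the C4 hydroxyl), while unbound ketones are not reduced by this reagent.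

Step 8
Reactants: 14 (3R,3aS,4S,8aR)-6,8a-dimethyl-3-(propan-2-yl)-1,2,3,3a,4,5,8,8a-octahydroazulene-3,4-diol
Product: 15 (3R,3aS,4S,6R,7S,8aR)-6,7-epoxy-6,8a-dimethyl-3-(propan-2-yl)decahydroazulene-3,4-diol
Conditions: VO(acac)2 (5 mol %), t-BuOOH (1.5 equiv, decane solution), CH2Cl2, 0 °C → rt
Reagents that add atoms: tert-butyl hydroperoxide, CC(C)(C)OO
Why: hydroxyl-directed epoxidation with VO(acac)2: the vanadate ester of the homoallylic C6 hydroxyl carries the alkyl peroxide to the α face of the trisubstituted C8=C9 bond, setting C8 and C9 cis to the C6 oxygen, while the remote tertiary C4 hydroxyl cannot reach the alkene.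

Step 9
Reactants: 15 (3R,3aS,4S,6R,7S,8aR)-6,7-epoxy-6,8a-dimethyl-3-(propan-2-yl)decahydroazulene-3,4-diol, 16 benzoyl chloride (1.5 equiv)
Product: 17 (3R,3aS,4S,6R,7S,8aR)-6,7-epoxy-3-hydroxy-6,8a-dimethyl-3-(propan-2-yl)decahydroazulen-4-yl benzoate
Conditions: pyridine (3 equiv), DMAP (0.1 equiv), CH2Cl2, 0 °C → rt
Reagents that add atoms: benzoyl chloride (compound 16), O=C(Cl)c1ccccc1
Why: DMAP-catalysed acylation of the secondary C6 hydroxyl; the tertiary C4 hydroxyl, flanked by the isopropyl group and the ring fusion, should not react, the basic medium keeps the epoxide closed and no stereocentre is touched.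

Compound list
1 | 2,5-dimethylanisole | COc1cc(C)ccc1C | starting material
2 | 1-methoxy-2,5-dimethylcyclohexa-1,4-diene | COC1=C(C)CC=C(C)C1 | intermediate
3 | bromoform | BrC(Br)Br | starting material
4 | dibromocarbene | Br[C]Br | intermediate
5 | rac-7,7-dibromo-1-methoxy-3,6-dimethylbicyclo[4.1.0]hept-3-ene (cis-fused cyclopropane; racemic, one enantiomer drawn) | CO[C@]12CC(C)=CC[C@@]1(C)C2(Br)Br | intermediate
6 | 2-bromo-3,6-dimethylcyclohepta-2,5-dien-1-one | CC1=CCC(C)=C(Br)C(=O)C1 | intermediate
7 | 3,6-dimethylcyclohepta-2,5-dien-1-one | CC1=CCC(C)=CC(=O)C1 | intermediate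
8 | methyl isobutyrate | COC(=O)C(C)C | starting material
9 | ethylmagnesium bromide | CC[Mg]Br | starting material
10 | 1-isopropylcyclopropan-1-ol | CC(C)C1(O)CC1 | intermediate
11 | bis(4-methyl-3-oxopentyl)zinc | CC(C)C(=O)CC[Zn]CCC(=O)C(C)C | intermediate
12 | (4-methyl-3-oxopentyl)zinc enolate (C5=C6–O–Zn) of (R)-3,6-dimethyl-3-(4-methyl-3-oxopentyl)cyclohept-5-en-1-one | CC(C)C(=O)CC[C@]1(C)CC=C(C)CC(O[Zn]CCC(=O)C(C)C)=C1 | intermediate
13 | (3R,3aR,8aR)-3-hydroxy-6,8a-dimethyl-3-(propan-2-yl)-2,3,3a,5,8,8a-hexahydroazulen-4(1H)-one (trans-fused; C1 methyl and C4 hydroxyl β, H-5 α) | CC(C)[C@]1(O)CC[C@]2(C)CC=C(C)CC(=O)[C@H]21 | intermediate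
14 | (3R,3aS,4S,8aR)-6,8a-dimethyl-3-(propan-2-yl)-1,2,3,3a,4,5,8,8a-octahydroazulene-3,4-diol (C4 hydroxyl β, C6 hydroxyl α) | CC(C)[C@]1(O)CC[C@]2(C)CC=C(C)C[C@H](O)[C@H]21 | intermediate
15 | (3R,3aS,4S,6R,7S,8aR)-6,7-epoxy-6,8a-dimethyl-3-(propan-2-yl)decahydroazulene-3,4-diol (epoxide and C6 hydroxyl α) | CC(C)[C@]1(O)CC[C@]2(C)C[C@@H]3O[C@]3(C)C[C@H](O)[C@H]21 | intermediate
16 | benzoyl chloride | O=C(Cl)c1ccccc1 | starting material
17 | (3R,3aS,4S,6R,7S,8aR)-6,7-epoxy-3-hydroxy-6,8a-dimethyl-3-(propan-2-yl)decahydroazulen-4-yl benzoate (CNP0340059.1) | CC(C)[C@]1(O)CC[C@]2(C)C[C@@H]3O[C@]3(C)C[C@H](OC(=O)c3ccccc3)[C@H]21 | target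

Total step count: 9. Longest linear sequence: 8 steps (steps 1–4 and 6–9, from 2,5-dimethylanisole); step 5 is a one-step branch.

Steps most likely to fail

Step 6. Transfer of the chelated homoenolate from zinc to copper and on to a fully substituted β-carbon may be too slow, so that the zinc alkoxide has time to shift the C8=C9 bond into conjugation. Enantiofacial control at C1 may be poor. Ring closure may stop at the more easily reached cis-fused aldolate without equilibrating. The fallback uses known chemistry, sets out from cyclopropanol 10 (with dienone 7 as partner) and returns at 13. N-Bromosuccinimide (CH2Cl2, 0 °C) should open 10 to 1-bromo-4-methylpentan-3-one F1. Ethylene glycol with TsOH (benzene, water removal) should give 2-(2-bromoethyl)-2-(propan-2-yl)-1,3-dioxolane F2, and Mg in THF should give {2-[2-(propan-2-yl)-1,3-dioxolan-2-yl]ethyl}magnesium bromide F3. Asymmetric 1,4-addition of F3 to 7 (Cu(OTf)2 and a chiral NHC precursor, Et2O, −30 °C), an established way to quaternary β-carbons on 3-methylcycloalkenones, should give (R)-3,6-dimethyl-3-{2-[2-(propan-2-yl)-1,3-dioxolan-2-yl]ethyl}cyclohept-5-en-1-one F4. PPTS in aqueous acetone should release (R)-3,6-dimethyl-3-(4-methyl-3-oxopentyl)cyclohept-5-en-1-one F5. KOH in MeOH at 0 °C should then close ring A by reversible intramolecular aldol addition to 13; regiocontrol of the enolate is weaker here than in step 6.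

Step 3. Once the ring has opened, the bromodienone can enolise and lose HBr, which aromatises the ring to a tropone, and the nitric acid formed can move the skipped double bond. The fallback sets out from 5 and returns at 7, bypassing 6 and step 4. Bu3SnH (1.0 equiv, Et2O, rt) should remove one bromine and give endo-7-bromo-1-methoxy-3,6-dimethylbicyclo[4.1.0]hept-3-ene F6 together with exo-7-bromo-1-methoxy-3,6-dimethylbicyclo[4.1.0]hept-3-ene F7. With AgNO3 in aqueous acetone only F6 can ionise with ring opening, and it should give 7 directly; F7 is inert and is removed by chromatography, at the cost of material.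

Step 4. The palladium hydride may add to the enone (1,4-reduction), or the double bonds may migrate on the metal. The fallback sets out from 6 and returns at 7. Luche reduction (NaBH4, CeCl3·7H2O, MeOH, −40 °C) should give 2-bromo-3,6-dimethylcyclohepta-2,5-dien-1-ol F8, which can no longer enolise. Bromine–lithium exchange with t-BuLi (3 equiv, THF, −78 °C) and quenching with MeOH should give 3,6-dimethylcyclohepta-2,5-dien-1-ol F9. MnO2 (CH2Cl2, rt) should oxidise the allylic alcohol back to 7.

Further compounds
F1 | step 6 | 1-bromo-4-methylpentan-3-one | CC(C)C(=O)CCBr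
F2 | step 6 | 2-(2-bromoethyl)-2-(propan-2-yl)-1,3-dioxolane | CC(C)C1(CCBr)OCCO1
F3 | step 6 | {2-[2-(propan-2-yl)-1,3-dioxolan-2-yl]ethyl}magnesium bromide | CC(C)C1(CC[Mg]Br)OCCO1
F4 | step 6 | (R)-3,6-dimethyl-3-{2-[2-(propan-2-yl)-1,3-dioxolan-2-yl]ethyl}cyclohept-5-en-1-one | CC(C)C1(CC[C@]2(C)CC=C(C)CC(=O)C2)OCCO1
F5 | step 6 | (R)-3,6-dimethyl-3-(4-methyl-3-oxopentyl)cyclohept-5-en-1-one | CC(C)C(=O)CC[C@]1(C)CC=C(C)CC(=O)C1
F6 | step 3 | rac-endo-7-bromo-1-methoxy-3,6-dimethylbicyclo[4.1.0]hept-3-ene (Br on the side of the six-membered ring; one enantiomer drawn) | CO[C@]12CC(C)=CC[C@@]1(C)[C@H]2Br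
F7 | step 3 | rac-exo-7-bromo-1-methoxy-3,6-dimethylbicyclo[4.1.0]hept-3-ene (Br on the side of OMe and CH3; one enantiomer drawn) | CO[C@]12CC(C)=CC[C@@]1(C)[C@@H]2Br
F8 | step 4 | rac-2-bromo-3,6-dimethylcyclohepta-2,5-dien-1-ol | CC1=CCC(C)=C(Br)C(O)C1
F9 | step 4 | rac-3,6-dimethylcyclohepta-2,5-dien-1-ol | CC1=CCC(C)=CC(O)C1
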